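## Structural features

The target is a germacranolide: a ten-membered carbocycle (C1–C10) with a trans-fused γ-lactone across C6–C7 (O6–C12(=O)–C11). The ring carries two trisubstituted olefins, C1=C10 (Z) and C4=C5 (E), so one ring olefin is cis and one is trans. There are five stereocentres: C6, C7 and C8 are contiguous on the ring (O6 trans to the C7 side chain, O8 cis to it), the quaternary C11 (OH, CH2Cl) adjoins C7 inside the lactone, and the allylic carbinol C2 is isolated. Fragile groups are the chlorohydrin (closes to the epoxide with base), the O8 acetate, the allylic alcohol at C2 and the 1(10),4-diene, which can cyclise across the ring under acid. The real difficulty is the medium ring with defined olefin geometry, combined with three adjacent ring stereocentres. The key step uses the fact that C10=C1–C2(O)–C3–C4=C5 is the ring-opened form of a 2-oxy-cyclohexa-1,3-diene (ring A: C10, C1, C2, C3, C4, C5) whose missing bond is C5–C10. C6–C9 then belong to ring B of a cis-fused decalin, on which C6, C7, C8 and the lactone can be set under six-membered-ring control.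

## Logic of the disconnections

31 ⇒ 30. The C13–Cl bond is cut last: chloride opens the spiro-epoxide of 30 at its primary carbon. This keeps the base-labile chlorohydrin out of every earlier step and stores C11 as a centre without enolisable hydrogen. The forward step may be only weakly acidic, because 31 holds an allylic alcohol and a 1,5-diene.

30 ⇒ 29. The C2–H bond is cut to the ketone. C2 is remote from the other stereocentres and is therefore set by a chiral reagent, and a C2 ketone is what the ring-opened enol ether delivers. The reduction must be 1,2-selective on a Z-enone and leave lactone, acetate and epoxide alone.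

29 ⇒ 28. The C3–H bond is cut, going back to the silyl enol ether. Protonation must occur at C3 (not C5) and in the cold, because 28 is a thermally labile hexatriene.

28 ⇒ 27 (key step). The bond C5–C10 is reconnected, so the C1=C10, C2=C3 and C4=C5 π bonds of 28 become the diene and the ring-fusion σ bond of 27. The ten-membered ring with two defined olefins is reduced to a cis-decalin. The forward step must turn H5 and C9 inward. Since a photochemical opening follows the ground-state half-chair, 27 must hold H5 and C9 pseudoaxial on ring A. This fixes the fusion as 5β-H/10β-CH3 and makes a rigid ring B (lactone already closed) part of the design. Epoxide and acetate ride through as spectators, so only three steps follow the photolysis.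

27 ⇒ 25 ⇒ 23. The O–Si bond on C2 and the acetyl–O8 bond are cut. 27 comes from enone 25 by kinetic enolisation, and 25 from silyl ether 23 by exchange of the O8 group. Placing the acetate before the photolysis removes any later need to tell O8 from O2.

23 ⇒ 22 ⇒ 19 ⇒ 18. The epoxide C–O bonds, the lactone bond O6–C12 and the C12–O bond are cut in turn, back to an isopropenyl group. In 18 this is the only electron-rich olefin, so allylic oxidation is unambiguous; after the key step two trisubstituted ring olefins would compete. The epoxide oxygen must enter from the H7 face, and the ring A enone must stay untouched.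

18 ⇒ 17 ⇒ 15. C3=C4 is cut by metathesis and C2–C3 by acyl substitution. An aldol closure was avoided: a diketone with two methyl ketone termini would give two regioisomeric cyclohexenones, and its base would equilibrate C5. Both arms must be cis on ring B.

15 ⇒ 14 ⇒ 13 ⇒ 12. C5–H, the exocyclic methylene carbon and the two epoxide C–O bonds are cut. The ring-fusion hydrogen must end anti to O6 and cis to the C10 methyl, the less stable arrangement, so it cannot be reached by equilibration. An epoxide opened with inversion by a palladium-bound hydride sets it stereospecifically. This demands epoxidation anti to the C7 substituent and hydride delivery to the substituted allyl terminus.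

12 ⇒ 10 ⇒ 9. The C5–C4 bond is cut between two sp2 carbons: the enol triflate of ketone 9 plus an acetyl anion equivalent. The former carvone carbonyl carbon becomes C5.

9 ⇒ 7. C10–C1 and C9–H are cut: conjugate reduction of the enone and alkylation of the resulting enolate. The quaternary centre must form anti to the C7 side chain, against the usual axial preference. For this reason the C8 oxygen is placed cis to the side chain beforehand, where it blocks the β face. Hydride is used because dissolving metal would expel a γ-oxygen.

7 ⇒ 6 ⇒ 4 ⇒ 2 ⇒ 1. The C8–O bond is cut: silyl ether, inversion at C8, and γ-oxygenation of 1 through its linear dienol ether 2. Compound 1 supplies C7 in the correct absolute configuration and all ring B carbons. Its γ-CH2 is activated only while the enone is present, so this oxygen goes in first.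

## Other disconnections considered

Alternative 1: cut C1=C10 by ring-closing metathesis.
- **Forward step:** the second-generation Grubbs catalyst would join a C10 2-methylallyl unit and a C1 vinyl unit that hang from O8 and O2 of one diisopropylsilylene, releasing ethylene and giving the eight-membered silaketal A1.
- **In favour:** two small fragments are united; C2 and C8 are each made separately under reagent control; the Z geometry is enforced by the eight-membered ring. On C1=C10 geometry and on C2 this plan is better than the chosen one.
- **Against:** A1 is still open with respect to the ten-membered ring. The C6–C7 bond, the trans lactone and C6/C7 must be made afterwards in a medium-ring closure. Metathesis onto a 1,1-disubstituted olefin is slow, and the tether costs steps to mount and remove.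
- **Comparison:** mechanistically it is thermal and catalytic, which equals or beats a dilute cold photolysis. Structurally it leaves the hardest bond for last, whereas the chosen plan has C6–C8 in place on a six-membered ring. Step economy should be about equal.

Alternative 2: cut C7–C11, with a temporary C8–C11 bond.
- **Forward step:** Rh2(OAc)4 would release nitrogen from a diazoacetyl group on O6; the carbenoid carbon C11 adds to the (E) C7=C8 silyl enol ether, closing lactone and cyclopropane together to give A2. Strain-release opening of C8–C11 would then unveil a C8 carbonyl.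
- **In favour:** intramolecular cyclopropanation is dependable; the tether fixes the lactone fusion from the single centre C6; the C8 carbonyl is ready for C8–C9 bond formation. On lactone stereocontrol it equals the chosen plan and needs no carbocyclic template.
- **Against:** C9 and C10 are absent from A2, so a ten-membered ring closure remains, with C8 and the C1=C10 geometry still to be controlled. C11 arrives as CH, so C13 and the tertiary hydroxyl must be added later, and a diazo compound must be handled.
- **Comparison:** both plans install the C11 functions late. Alternative 2 is weaker on ring formation and probably somewhat longer.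

Alternative 3: cut C8–C9.
- **Forward step:** a C8 aldehyde and an α-substituted allylic pinacol boronate (C9H2=C10(CH3)–C1H(Bpin)) in one chain would react through a six-membered chair. This forms C8–C9, shifts the olefin to C10=C1 and closes the ten-membered ring to A3.
- **In favour:** one step makes the ring, the C8 carbinol and the Z olefin through a closed transition state, which is at least as reliable as the conformational control of the photolysis. C2 is set beforehand, and A3 is only a few steps from the target. This is the best step economy of the four plans.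
- **Against:** a configurationally pure α-boryl allyl unit next to the C2 silyl ether must be made and preserved. The ring closure competes with oligomerisation and needs high dilution. C8 relative to C7 is decided in a macrocyclic transition state, and C13 and the C11 hydroxyl are still missing.
- **Comparison:** the chosen plan pays the ring strain with a photon in a unimolecular, concentration-independent step and sets C6–C8 on a chair, but it is longer.

Key step: step 19

Remark on numbering: eudesmane/germacrane numbering is used for all intermediates (C14 = methyl on C10, C15 = methyl on C4, C11–C13 = side chain on C7); β is the face of ring B that carries the C7 side chain, α the face of H7.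

Remark on stereochemistry: the enol-ether bond C2=C3 of 28 is E by the sequence rule (oxygen outranks C1), although the ring carbons C1 and C4 are cis on it; the ring fusion of 27 is 5β-H/10β-CH3 for the reason given under step 19.

## Steps

Step 1
Reactants: 1 (R)-carvone
Product: 2 linear trimethylsilyl dienol ether of carvone (C5(OSiMe3)=C10, C9=C8)
Conditions: MeMgBr, FeCl3 (cat.), Et2O, −20 °C; Me3SiCl, Et3N, HMPA, −20 °C to rt
Reagents that add atoms: chlorotrimethylsilane, C[Si](C)(C)Cl
Why: Thermodynamic enolisation of an enone: the iron-ate base from MeMgBr and catalytic FeCl3 should remove the γ-hydrogen at C8 and give the through-conjugated dienolate, which is silylated on oxygen; C7 is not touched.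

Step 2
Reactants: 2 linear trimethylsilyl dienol ether of carvone
Product: 4 (4S,5R)-4-hydroxycarvone (8α-OH, trans to the isopropenyl group), via epoxy silyl enol ether 3 (not isolated)
Conditions: mCPBA, NaHCO3, CH2Cl2, −20 °C; then citric acid, aq. MeOH
Reagents that add atoms: 3-chloroperoxybenzoic acid, OOC(=O)c1cccc(Cl)c1
Why: Vinylogous Rubottom oxidation: the peracid should epoxidise the terminal C8=C9 bond of the electron-rich silyloxydiene (much faster than the isopropenyl group) anti to the C7 substituent, and collapse of the epoxide with loss of silicon returns the enone with the new hydroxyl on C8; its configuration is turned in step 3.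

Step 3
Reactants: 4 (4S,5R)-4-hydroxycarvone
Product: 6 (4R,5R)-4-hydroxycarvone (8β-OH, cis to the isopropenyl group), via 4-nitrobenzoate 5 (not isolated)
Conditions: PPh3, DIAD, 4-nitrobenzoic acid, THF, 0 °C; then K2CO3, MeOH, 0 °C
Reagents that add atoms: 4-nitrobenzoic acid, OC(=O)c1ccc(cc1)[N+](=O)[O-]
Why: Mitsunobu inversion (SN2 at the allylic carbinol C8) followed by methanolysis of the activated ester should give the cis alcohol; the 8β-oxygen is the configuration of the target and the control element for step 5.

Step 4
Reactants: 6 (4R,5R)-4-hydroxycarvone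
Product: 7 (4R,5R)-4-(triethylsilyloxy)carvone
Conditions: Et3SiCl, imidazole, DMF, 0 °C
Reagents that add atoms: chlorotriethylsilane, CC[Si](Cl)(CC)CC
Why: Standard silylation of a secondary alcohol; the triethylsilyl ether tolerates hydride, amide bases, palladium catalysis, titanium and Grignard reagents and is removed in step 16.

Step 5
Reactants: 7 (4R,5R)-4-(triethylsilyloxy)carvone
Product: 9 keto ester with quaternary C10 (CH3 β, CH2CO2Me α), via lithium enolate 8 (not isolated)
Conditions: LiBH(s-Bu)3, THF, −78 °C; then BrCH2CO2Me, HMPA, −78 to 0 °C
Reagents that add atoms: methyl bromoacetate, COC(=O)CBr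
Why: Reductive alkylation: conjugate hydride addition gives the C5–C10 enolate regiospecifically without a carbanion at C9, so the C8 silyloxy group is not expelled; the electrophile should enter C10 on the α face because the β face is blocked by the cis-disposed C7 isopropenyl and syn-axial C8 silyloxy groups.

Step 6
Reactants: 9 keto ester
Product: 10 enol triflate (C5(OTf)=C6)
Conditions: KN(SiMe3)2, PhNTf2, THF, −78 °C
Reagents that add atoms: N-phenylbis(trifluoromethanesulfonimide), FC(F)(F)S(=O)(=O)N(c1ccccc1)S(=O)(=O)C(F)(F)F
Why: Enol triflate formation: C10 is quaternary, so the ketone can only enolise towards C6, and it is more acidic than the ester.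

Step 7
Reactants: 10 enol triflate
Product: 12 methyl ketone on C5 (C5=C6 enone), via ethoxydiene 11 (not isolated)
Conditions: Bu3SnC(OEt)=CH2, Pd(PPh3)4 (cat.), LiCl, THF, 65 °C; then 0.5 M HCl, THF, 0 °C
Reagents that add atoms: tributyl(1-ethoxyvinyl)stannane, CCCC[Sn](CCCC)(CCCC)C(=C)OCC; water, O
Why: Stille coupling of an alkenyl triflate with an acetyl anion equivalent, then mild hydrolysis of the enol ether; this attaches C4 and C15 to C5 and leaves C5=C6 activated for oxygenation.

Step 8
Reactants: 12 methyl ketone on C5 (enone)
Product: 13 5α,6α-epoxy ketone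
Conditions: t-BuOOH, BnNMe3OH (cat.), THF, 0 °C
Reagents that add atoms: tert-butyl hydroperoxide, CC(C)(C)OO
Why: Weitz–Scheffer epoxidation: the hydroperoxide anion should add to C6 anti to the neighbouring C7 isopropenyl group and close on C5, placing both epoxide bonds on the α face (C6–O as in the target); only the enone is electrophilic enough to react.

Step 9
Reactants: 13 5α,6α-epoxy ketone
Product: 14 alkenyl oxirane (isopropenyl on C5)
Conditions: Cp2Ti(μ-CH2)(μ-Cl)AlMe2, pyridine, THF, −40 to 0 °C
Reagents that add atoms: Tebbe reagent, C[Al](C)Cl.C=[Ti](C1C=CC=C1)C1C=CC=C1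
Why: Tebbe methylenation is non-basic, so the hindered methyl ketone is not enolised (no Claisen closure onto the ester), and at low temperature ketones react well before esters.

Step 10
Reactants: 14 alkenyl oxirane
Product: 15 hydroxy ester (6α-OH, 5β-H, isopropenyl on C5 α)
Conditions: Pd2(dba)3·CHCl3 (cat.), n-Bu3P, HCO2H, Et3N, dioxane, rt
Reagents that add atoms: none
Why: Tsuji hydrogenolysis of an alkenyl oxirane: zerovalent palladium ionises the allylic C5–O bond with inversion and the formate-derived hydride is passed from palladium to the more substituted allyl terminus C5 (terminal olefin kept), so hydrogen should enter on the β face, cis to the C10 methyl and anti to O6.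

Step 11
Reactants: 15 hydroxy ester
Product: 17 vinyl ketone (C10–CH2–CO–CH=CH2), via Weinreb amide 16 (not isolated)
Conditions: MeNH(OMe)·HCl, i-PrMgCl, THF, −20 °C; then CH2=CHMgBr, −20 to 0 °C; cold 1 M HCl
Reagents that add atoms: N,O-dimethylhydroxylamine hydrochloride (in 16 only), CNOC.Cl; vinylmagnesium bromide, C=C[Mg]Br
Why: Weinreb ketone synthesis in one flask: the chelated tetrahedral intermediate stops at the ketone stage, the C6 hydroxyl is carried as its alkoxide, and any δ-lactone formed onto O6 is opened by the amide anion to the same product.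

Step 12
Reactants: 17 vinyl ketone
Product: 18 cis-fused enone, 6α-hydroxy-8β-(triethylsilyloxy)-5β-eudesma-3,11(13)-dien-2-one
Conditions: second-generation Grubbs catalyst RuCl2(=CHPh)(PCy3)(H2IMes) (cat.), CH2Cl2, 40 °C
Reagents that add atoms: none
Why: Ring-closing metathesis between the enone vinyl group and the C5 isopropenyl group forms C3=C4 and closes six-membered ring A with the enone regiochemistry fixed; both arms are on the α face, so the decalin is cis-fused, and C5 never sees base.

Step 13
Reactants: 18 cis-fused enone
Product: 19 6α,12-diol
Conditions: SeO2 (cat.), t-BuOOH, CH2Cl2, 0 °C to rt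
Reagents that add atoms: tert-butyl hydroperoxide, CC(C)(C)OO
Why: Selenium dioxide allylic oxidation (ene reaction, then 2,3-shift) should attack the only electron-rich olefin, the isopropenyl group, at its methyl carbon (C12); the enone olefin is inert, and any over-oxidised material converges in step 14.

Step 14
Reactants: 19 6α,12-diol
Product: 22 α-methylene-γ-lactone (6α,12-olide), via hydroxy enal 20 (not isolated), via lactol 21 (not isolated)
Conditions: TEMPO (cat.), PhI(OAc)2, CH2Cl2, rt
Reagents that add atoms: none
Why: TEMPO/PhI(OAc)2 oxidative lactonisation: the primary allylic alcohol is oxidised first, the enal closes with O6 to a five-membered lactol and this is oxidised to the trans-fused lactone, which from here on holds ring B in the chair with O6 and C11 equatorial.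

Step 15
Reactants: 22 α-methylene-γ-lactone
Product: 23 11α,13-epoxy lactone
Conditions: t-BuOOH, DBU, CH2Cl2, 0 °C
Reagents that add atoms: tert-butyl hydroperoxide, CC(C)(C)OO
Why: Nucleophilic (Weitz–Scheffer type) epoxidation of the unhindered exocyclic acrylate: the peroxide adds to C13 and the lactone enolate closes on oxygen from the H7 face, away from C8 and its silyloxy group, which sets C11; the β,β-disubstituted ring A enone should react much more slowly.

Step 16
Reactants: 23 11α,13-epoxy lactone
Product: 24 8β-alcohol
Conditions: HF·pyridine, pyridine, THF, 0 °C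
Reagents that add atoms: none
Why: Fluoride cleavage of the secondary triethylsilyl ether; the buffered reagent should spare the epoxide, which is deactivated towards acid by the adjacent carbonyl.

Step 17
Reactants: 24 8β-alcohol
Product: 25 8β-acetoxy-11α,13-epoxy-2-oxo-5β-eudesm-3-en-6α,12-olide
Conditions: Ac2O, pyridine, DMAP (cat.), CH2Cl2, 0 °C to rt
Reagents that add atoms: acetic anhydride, CC(=O)OC(C)=O
Why: Acylation of the only free hydroxyl; the ester of the target is installed before the photolysis, so O8 never has to be told apart from O2.

Step 18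
Reactants: 25 8β-acetoxy enone
Product: 27 cis-fused 2-(tert-butyldimethylsilyloxy)-1,3-diene, via lithium dienolate 26 (not isolated)
Conditions: LiN(SiMe3)2, THF, −78 °C; t-BuMe2SiCl, HMPA, −78 °C
Reagents that add atoms: tert-butylchlorodimethylsilane, CC(C)(C)[Si](C)(C)Cl
Why: Kinetic α′-deprotonation at C1 of a 3-methylcyclohex-2-enone-type ketone gives the cross-conjugated dienolate, trapped on oxygen; the ketone is more acidic than the acetate, the lactone has no α-hydrogen, and the γ-hydrogen at C5 is not removed at −78 °C.

Step 19
Reactants: 27 cis-fused 2-(tert-butyldimethylsilyloxy)-1,3-diene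
Product: 28 ten-membered (1(10)Z,2E,4E)-triene 2-silyl enol ether
Conditions: hν (300 nm, Pyrex), degassed Et2O, −78 °C, partial conversion
Reagents that add atoms: none
Why: Excitation of the homoannular silyloxydiene (about 275–300 nm) should lead to conrotatory opening of the six-electron system made of the two π bonds and σ(C5–C10): C5–C10 is cleaved and C1=C10, C2=C3 (silyl enol ether) and C4=C5 are formed. The closest known reactions are the photochemical openings of ring-fused cyclohexa-1,3-dienes (steroidal 5,7-dienes; decalin-1,3-dienes to cyclodeca-1,3,5-trienes); the silyloxy group only moves the absorption to longer wavelength. No ring is closed by bond formation: the ten-membered ring is released by breaking the bond shared by rings A and B, so closure-mode descriptors do not apply, and no stereocentre is created (C5 and C10 become trigonal). The step needs torquoselectivity, which in the excited state follows the ground-state half-chair by least motion: groups pseudoaxial on ring A end up inside, pseudoequatorial ones outside. In 27 the trans lactone holds ring B in the chair with C11 and O6 equatorial, which puts C4 axial and C1 equatorial on ring B; H5 and C9 are then pseudoaxial on ring A and turn inward while C6 and the C10 methyl turn outward, giving C4=C5 E and C1=C10 Z. The cis isomer with 5α-H/10α-CH3 would be held in the opposite half-chair and should give the 1(10)E,4Z triene, which is why 27 is built with 5β-H/10β-CH3. Low temperature and the 300 nm cut-off limit thermal disrotatory reclosure, hydrogen shifts and secondary photolysis; unchanged 27 is recovered and 28 is taken cold into step 20.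

Step 20
Reactants: 28 ten-membered triene 2-silyl enol ether
Product: 29 8β-acetoxy-11α,13-epoxy-2-oxogermacra-1(10)Z,4E-dien-6α,12-olide
Conditions: Bu4NF, AcOH, THF, −78 °C
Reagents that add atoms: none
Why: Fluoride cleaves the silyl enol ether, and kinetic protonation of the dienolate by acetic acid at the α-carbon C3 should give the β,γ-unsaturated ketone with C4=C5 in place; this removes the triene and with it the thermal reclosure path.

Step 21
Reactants: 29 2-oxo germacradienolide
Product: 30 (2S)-8β-acetoxy-11α,13-epoxy-2-hydroxygermacra-1(10)Z,4E-dien-6α,12-olide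
Conditions: (R)-2-methyl-CBS-oxazaborolidine (cat.), catecholborane, toluene/CH2Cl2, −78 °C
Reagents that add atoms: none
Why: Corey–Bakshi–Shibata reduction: the alkenyl side (C1) acts as the large group, so the (R)-catalyst should deliver hydride to give the 2S alcohol; catecholborane leaves lactone, acetate, epoxide and olefins untouched.

Step 22
Reactants: 30 (2S)-epoxy alcohol
Product: 31 (2S,6R,7R,8R,11S)-8-acetoxy-13-chloro-2,11-dihydroxygermacra-1(10)Z,4E-dien-6,12-olide (target)
Conditions: LiCl, AcOH, THF, rt
Reagents that add atoms: lithium chloride, [Li+].[Cl-]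
Why: Acid-assisted SN2 opening of the spiro-epoxide by chloride at the primary C13 (C11 is quaternary and α to the carbonyl), so the C11 oxygen keeps its configuration; the weak acid should not trigger transannular cyclisation or ionisation at C2, and the step is last because the chlorohydrin reverts to the epoxide with base.

## Compound list

1 | (R)-carvone | CC1=CC[C@H](CC1=O)C(C)=C | starting material
2 | 1-(trimethylsilyloxy)-2-methyl-5-(prop-1-en-2-yl)cyclohexa-1,3-diene, linear dienol ether of 1 (C5(OSi)=C10, C9=C8; C7 as in 1) | CC1=C(O[Si](C)(C)C)C[C@@H](C=C1)C(C)=C | intermediate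
3 | 8α,9α-epoxide of 2 (not isolated) | CC1=C(O[Si](C)(C)C)C[C@@H]([C@H]2O[C@@H]12)C(C)=C | intermediate
4 | (4S,5R)-4-hydroxycarvone (8α-OH, trans to isopropenyl) | CC1=C[C@H](O)[C@H](CC1=O)C(C)=C | intermediate
5 | (4R,5R)-4-(4-nitrobenzoyloxy)carvone (not isolated) | CC1=C[C@@H](OC(=O)c2ccc(cc2)[N+](=O)[O-])[C@H](CC1=O)C(C)=C | intermediate
6 | (4R,5R)-4-hydroxycarvone (8β-OH, cis to isopropenyl) | CC1=C[C@@H](O)[C@H](CC1=O)C(C)=C | intermediate
7 | (4R,5R)-4-(triethylsilyloxy)carvone | CC1=C[C@@H](O[Si](CC)(CC)CC)[C@H](CC1=O)C(C)=C | intermediate
8 | lithium enolate (C5–OLi, C5=C10) of 8β-(triethylsilyloxy)dihydrocarvone (not isolated) | CC1=C([O-])C[C@@H]([C@H](O[Si](CC)(CC)CC)C1)C(C)=C.[Li+] | intermediate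
9 | methyl 2-[1-methyl-2-oxo-4-(prop-1-en-2-yl)-5-(triethylsilyloxy)cyclohexyl]acetate; C10: CH3 β, CH2CO2Me α; 8β-OSiEt3; 7β-isopropenyl | COC(=O)C[C@]1(C)C[C@@H](O[Si](CC)(CC)CC)[C@H](CC1=O)C(C)=C | intermediate
10 | enol triflate of 9 (C5(OTf)=C6) | COC(=O)C[C@]1(C)C[C@@H](O[Si](CC)(CC)CC)[C@H](C=C1OS(=O)(=O)C(F)(F)F)C(C)=C | intermediate
11 | 1-ethoxyvinyl diene (C5–C(OEt)=CH2, C5=C6) (not isolated) | COC(=O)C[C@]1(C)C[C@@H](O[Si](CC)(CC)CC)[C@H](C=C1C(=C)OCC)C(C)=C | intermediate
12 | methyl ketone on C5 (acetyl = C4, C15; C5=C6) | COC(=O)C[C@]1(C)C[C@@H](O[Si](CC)(CC)CC)[C@H](C=C1C(C)=O)C(C)=C | intermediate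
13 | 5α,6α-epoxy ketone | COC(=O)C[C@]1(C)C[C@@H](O[Si](CC)(CC)CC)[C@H]([C@@H]2O[C@]12C(C)=O)C(C)=C | intermediate
14 | 5α,6α-epoxide with isopropenyl on C5 (alkenyl oxirane) | COC(=O)C[C@]1(C)C[C@@H](O[Si](CC)(CC)CC)[C@H]([C@@H]2O[C@]12C(C)=C)C(C)=C | intermediate
15 | hydroxy ester: 6α-OH, 5β-H, isopropenyl on C5 (α), CH2CO2Me on C10 (α) | COC(=O)C[C@]1(C)C[C@@H](O[Si](CC)(CC)CC)[C@H]([C@H](O)[C@@H]1C(C)=C)C(C)=C | intermediate
16 | N-methoxy-N-methylamide of 15 (not isolated) | CON(C)C(=O)C[C@]1(C)C[C@@H](O[Si](CC)(CC)CC)[C@H]([C@H](O)[C@@H]1C(C)=C)C(C)=C | intermediate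
17 | vinyl ketone (C10–CH2–CO–CH=CH2), otherwise as 15 | C=CC(=O)C[C@]1(C)C[C@@H](O[Si](CC)(CC)CC)[C@H]([C@H](O)[C@@H]1C(C)=C)C(C)=C | intermediate
18 | 6α-hydroxy-8β-(triethylsilyloxy)-5β-eudesma-3,11(13)-dien-2-one (cis-fused: 5β-H, 10β-CH3) | CC[Si](CC)(CC)O[C@@H]1C[C@@]2(C)CC(=O)C=C(C)[C@H]2[C@@H](O)[C@@H]1C(C)=C | intermediate
19 | 6α,12-dihydroxy-8β-(triethylsilyloxy)-5β-eudesma-3,11(13)-dien-2-one | CC[Si](CC)(CC)O[C@@H]1C[C@@]2(C)CC(=O)C=C(C)[C@H]2[C@@H](O)[C@@H]1C(=C)CO | intermediate
20 | 12-aldehyde of 19 (hydroxy enal, not isolated) | CC[Si](CC)(CC)O[C@@H]1C[C@@]2(C)CC(=O)C=C(C)[C@H]2[C@@H](O)[C@@H]1C(=C)C=O | intermediate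
21 | 6α,12-lactol (both anomers, not isolated) | CC[Si](CC)(CC)O[C@@H]1C[C@@]2(C)CC(=O)C=C(C)[C@H]2[C@H]3OC(O)C(=C)[C@@H]31 | intermediate
22 | 2-oxo-8β-(triethylsilyloxy)-5β-eudesma-3,11(13)-dien-6α,12-olide | CC[Si](CC)(CC)O[C@@H]1C[C@@]2(C)CC(=O)C=C(C)[C@H]2[C@H]3OC(=O)C(=C)[C@@H]31 | intermediate
23 | 11α,13-epoxy-2-oxo-8β-(triethylsilyloxy)-5β-eudesm-3-en-6α,12-olide | CC[Si](CC)(CC)O[C@@H]1C[C@@]2(C)CC(=O)C=C(C)[C@H]2[C@H]3OC(=O)[C@]4(CO4)[C@@H]31 | intermediate
24 | 11α,13-epoxy-8β-hydroxy-2-oxo-5β-eudesm-3-en-6α,12-olide | O[C@@H]1C[C@@]2(C)CC(=O)C=C(C)[C@H]2[C@H]3OC(=O)[C@]4(CO4)[C@@H]31 | intermediate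
25 | 8β-acetoxy-11α,13-epoxy-2-oxo-5β-eudesm-3-en-6α,12-olide | CC(=O)O[C@@H]1C[C@@]2(C)CC(=O)C=C(C)[C@H]2[C@H]3OC(=O)[C@]4(CO4)[C@@H]31 | intermediate
26 | lithium cross-conjugated dienolate of 25 (C1=C2–OLi, C3=C4) (not isolated) | CC(=O)O[C@@H]1C[C@@]2(C)C=C([O-])C=C(C)[C@H]2[C@H]3OC(=O)[C@]4(CO4)[C@@H]31.[Li+] | intermediate
27 | 8β-acetoxy-2-(tert-butyldimethylsilyloxy)-11α,13-epoxy-5β-eudesma-1,3-dien-6α,12-olide (cis-fused precursor of the key step) | CC(=O)O[C@@H]1C[C@@]2(C)C=C(O[Si](C)(C)C(C)(C)C)C=C(C)[C@H]2[C@H]3OC(=O)[C@]4(CO4)[C@@H]31 | intermediate
28 | 8β-acetoxy-2-(tert-butyldimethylsilyloxy)-11α,13-epoxygermacra-1(10)Z,2E,4E-trien-6α,12-olide (product of the key step) | CC(=O)O[C@@H]1C/C(C)=C\C(O[Si](C)(C)C(C)(C)C)=C/C(C)=C/[C@H]2OC(=O)[C@]3(CO3)[C@@H]21 | intermediate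
29 | 8β-acetoxy-11α,13-epoxy-2-oxogermacra-1(10)Z,4E-dien-6α,12-olide | CC(=O)O[C@@H]1C/C(C)=C\C(=O)C/C(C)=C/[C@H]2OC(=O)[C@]3(CO3)[C@@H]21 | intermediate
30 | (2S)-8β-acetoxy-11α,13-epoxy-2-hydroxygermacra-1(10)Z,4E-dien-6α,12-olide | CC(=O)O[C@@H]1C/C(C)=C\[C@@H](O)C/C(C)=C/[C@H]2OC(=O)[C@]3(CO3)[C@@H]21 | intermediate
31 | (2S,6R,7R,8R,11S)-8-acetoxy-13-chloro-2,11-dihydroxygermacra-1(10)Z,4E-dien-6,12-olide | CC(=O)O[C@@H]1C/C(C)=C\[C@@H](O)C/C(C)=C/[C@H]2OC(=O)[C@](O)(CCl)[C@@H]21 | target

## Step count and least certain steps

Total step count: 22. Longest linear sequence: 22 steps, from 1 to 31.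

Step 19 (key step). The most likely failure is loss of torquoselectivity or an unfavourable photostationary composition. If ring B of 27 relaxes towards a twist form, the other half-chair of ring A becomes populated and opens to the 1(10)E,4Z isomer. In addition 28 absorbs near 300 nm and can reclose (thermally, in the disrotatory sense, to a trans-fused diene) or undergo hydrogen shifts. The fallback changes the stereochemical approach and sets out from 25. Base equilibration at C5, the γ-position of the enone (DBU, toluene, heat), should favour the trans-fused enone F1, which no longer has C4 axial on ring B. Enolisation and silylation as in step 18 would give the trans-fused silyloxydiene F2. A trans-fused diene has both angular substituents pseudoaxial and therefore only one least-motion mode, so irradiation should give the (1(10)E,2E,4E)-triene F3. Buffered fluoride as in step 20 would give the (1(10)E,4E)-ketone F4. Direct irradiation of the enone band near 350 nm (or reversible thiol addition) should then isomerise only the conjugated C1=C10 bond, and the Z isomer 29 is separated from the stationary mixture, at which point the route is rejoined.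

Step 2. The most likely failure is attack of the peracid at the more substituted enol-ether bond (oxygen on C10) or at the isopropenyl group, because three olefins compete for an electrophilic oxidant. The fallback sets out from 2 and uses a cycloaddition instead: singlet oxygen (O2, hν, tetraphenylporphyrin, CH2Cl2, −78 °C) should add across C5 and C8 of the cyclohexadiene, anti to the isopropenyl group, to give the endoperoxide F5. Reduction of the O–O bond (PPh3) and loss of silanol on work-up return 4.

Step 15. The most likely failure is competing epoxidation of the ring A enone, base-induced epimerisation at C5 (which would drain material into the trans-fused series), or incomplete facial control at C11. The fallback sets out from 19 and moves the epoxidation before the lactonisation, under reagent control. Asymmetric epoxidation of the 2-substituted allylic alcohol (Ti(OiPr)4, L-(+)-diethyl tartrate, t-BuOOH, 4 Å sieves, CH2Cl2, −20 °C) should give the epoxy diol F6 without base and without touching the enone. TEMPO/PhI(OAc)2 as in step 14 then closes the lactone and gives 23.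

Step 21. The most likely failure is poor facial selectivity, because the conformation of the ten-membered ring may override the catalyst. The fallback sets out from 29 and uses substrate control plus inversion. Reduction with NaBH4/CeCl3 in MeOH at −78 °C is taken to follow the ring bias; if this gives the (2R)-alcohol F7, Mitsunobu reaction with formic acid (PPh3, DIAD, THF) should give the inverted (2S)-formate F8. KHCO3 in MeOH cleaves the formate in the presence of the acetate and gives 30.

## Further compounds

F1 | step 19 | 8β-acetoxy-11α,13-epoxy-2-oxo-5α-eudesm-3-en-6α,12-olide (trans-fused C5 epimer of 25) | CC(=O)O[C@@H]1C[C@@]2(C)CC(=O)C=C(C)[C@@H]2[C@H]3OC(=O)[C@]4(CO4)[C@@H]31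
F2 | step 19 | 8β-acetoxy-2-(tert-butyldimethylsilyloxy)-11α,13-epoxy-5α-eudesma-1,3-dien-6α,12-olide (trans-fused) | CC(=O)O[C@@H]1C[C@@]2(C)C=C(O[Si](C)(C)C(C)(C)C)C=C(C)[C@@H]2[C@H]3OC(=O)[C@]4(CO4)[C@@H]31
F3 | step 19 | 8β-acetoxy-2-(tert-butyldimethylsilyloxy)-11α,13-epoxygermacra-1(10)E,2E,4E-trien-6α,12-olide | CC(=O)O[C@@H]1C/C(C)=C/C(O[Si](C)(C)C(C)(C)C)=C\C(C)=C\[C@H]2OC(=O)[C@]3(CO3)[C@@H]21
F4 | step 19 | 8β-acetoxy-11α,13-epoxy-2-oxogermacra-1(10)E,4E-dien-6α,12-olide | CC(=O)O[C@@H]1C/C(C)=C/C(=O)C/C(C)=C/[C@H]2OC(=O)[C@]3(CO3)[C@@H]21
F5 | step 2 | 5,8-epidioxide of 2 (peroxide bridge on the α face, trimethylsilyloxy on C5) | CC1=C[C@@H]2OO[C@@]1(O[Si](C)(C)C)C[C@@H]2C(C)=C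
F6 | step 15 | 11α,13-epoxy-6α,12-dihydroxy-8β-(triethylsilyloxy)-5β-eudesm-3-en-2-one | CC[Si](CC)(CC)O[C@@H]1C[C@@]2(C)CC(=O)C=C(C)[C@H]2[C@@H](O)[C@@H]1[C@@]3(CO3)CO
F7 | step 21 | (2R)-8β-acetoxy-11α,13-epoxy-2-hydroxygermacra-1(10)Z,4E-dien-6α,12-olide (C2 epimer of 30) | CC(=O)O[C@@H]1C/C(C)=C\[C@H](O)C/C(C)=C/[C@H]2OC(=O)[C@]3(CO3)[C@@H]21
F8 | step 21 | (2S)-2-formate of 30 | CC(=O)O[C@@H]1C/C(C)=C\[C@@H](OC=O)C/C(C)=C/[C@H]2OC(=O)[C@]3(CO3)[C@@H]21
A1 | alternative 1 | eight-membered diisopropylsilaketal across O8 and O2 with Z C1=C10, enoate on C8 and p-methoxybenzyl-protected C6 side chain | COC(=O)/C=C/[C@H]1C/C(C)=C\[C@H](C/C(C)=C/COCc2ccc(OC)cc2)O[Si](C(C)C)(C(C)C)O1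
A2 | alternative 2 | cyclopropane-fused γ-lactone (3-oxabicyclo[3.1.0]hexan-2-one) with exo C8 triisopropylsilyloxy group and C2 silyl ether side chain | O=C1O[C@H](/C=C(C)/C[C@H](O[Si](C)(C)C(C)(C)C)C=C)[C@H]2[C@H](O[Si](C(C)C)(C(C)C)C(C)C)[C@@H]12
A3 | alternative 3 | 8-hydroxy-2-(tert-butyldimethylsilyloxy)-13-norgermacra-1(10)Z,4E-dien-6,12-olide | O[C@@H]1C/C(C)=C\[C@@H](O[Si](C)(C)C(C)(C)C)C/C(C)=C/[C@H]2OC(=O)C[C@@H]21
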